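**Assumptions:** atom labels (C-1 to C-15, primed for the dienophile-derived half) follow xanthanolide numbering. In step 1 the (R)-BINAP complex is taken to give the (S)-lactone; the ligand antipode is used if the sense proves opposite.

## Retrosynthetic overview

1. The target comes from γ-hydroxylation (C-1) of a β,γ-unsaturated ketone, which is the Diels–Alder dimer of 8-epi-xanthatin.
2. The dimer comes from a [4+2] reaction between the C5=C1–C2=C3 dienone of one 8-epi-xanthatin and the exocyclic C11′=C13′ alkene of a second (bonds C3–C11′ and C5–C13′; cyclohexene ring and spiro centre).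
3. 8-epi-Xanthatin comes from domino ring-closing enyne metathesis/cross metathesis with methyl vinyl ketone on an enyne α-methylene lactone (seven-membered ring).
4. The enyne lactone comes from a catalyst-controlled allylboration/lactonisation of (S)-3-methylpent-4-ynal with a 2-(methoxycarbonyl)allylboronate (γ-lactone ring, C-7/C-8).
5. The aldehyde comes from α-methylene-γ-butyrolactone; the boronate from 2-bromoacrolein and allylmagnesium bromide. Ring order: γ-lactone, then cycloheptene, then spiro-cyclohexene.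

## Route

**Step 1**
Reactants: 1 3-methylideneoxolan-2-one
Product: 2 (3S)-3-methyloxolan-2-one
Conditions: H2 (100 atm), Ru(OAc)2[(R)-BINAP] (0.5 mol%), CH2Cl2, 50 °C
Reagents that add atoms: none
Why: Ru–BINAP asymmetric hydrogenation of the exocyclic enoate, in which carbonyl coordination to ruthenium fixes the enantioface and sets the future C-10 methyl stereocentre (S).

**Step 2**
Reactants: 2 (3S)-3-methyloxolan-2-one
Product: 3 (3S)-3-methyloxolan-2-ol
Conditions: i-Bu2AlH (1.1 equiv), CH2Cl2, –78 °C; aq. potassium sodium tartrate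
Reagents that add atoms: none
Why: Partial hydride reduction of the lactone stops at the lactol because the tetrahedral aluminate is stable at –78 °C, and the α-stereocentre is untouched.

**Step 3**
Reactants: 3 (3S)-3-methyloxolan-2-ol
Product: 5 (3S)-3-methylpent-4-yn-1-ol, via open-chain hydroxy aldehyde 4 (not isolated)
Conditions: Ohira–Bestmann reagent (1.5 equiv), K2CO3 (2 equiv), MeOH, 0 °C → rt
Reagents that add atoms: dimethyl (1-diazo-2-oxopropyl)phosphonate, CC(=O)C(=[N+]=[N-])P(=O)(OC)OC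
Why: Seyferth–Gilbert homologation (Ohira–Bestmann variant) on the aldehyde tautomer of the lactol converts C=O into the terminal alkyne (C-1/C-2) under conditions mild enough to keep the α-methyl centre from epimerising.

**Step 4**
Reactants: 5 (3S)-3-methylpent-4-yn-1-ol
Product: 6 (3S)-3-methylpent-4-ynal
Conditions: Dess–Martin periodinane (1.2 equiv), CH2Cl2, 0 °C → rt; used as a solution
Reagents that add atoms: none
Why: Dess–Martin oxidation of the primary alcohol under neutral conditions gives the volatile aldehyde, whose stereocentre is β to the carbonyl and cannot enolise.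

**Step 5**
Reactants: 7 2-bromoprop-2-enal; 8 allylmagnesium bromide
Product: 9 2-bromohexa-1,5-dien-3-ol (racemic)
Conditions: Et2O, –78 °C; then aq. NH4Cl
Reagents that add atoms: none
Why: Grignard 1,2-addition to the enal carbonyl gives the bromo-dienol; its carbinol centre is racemic and is destroyed in step 8.

**Step 6**
Reactants: 9 2-bromohexa-1,5-dien-3-ol
Product: 10 methyl 3-hydroxy-2-methylidenehex-5-enoate (racemic)
Conditions: Pd(OAc)2 (5 mol%), PPh3 (10 mol%), CO (3 atm), Et3N (2 equiv), MeOH, 60 °C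
Reagents that add atoms: carbon monoxide, [C-]#[O+]; methanol, CO
Why: Palladium-catalysed methoxycarbonylation of the vinyl bromide (oxidative addition to zerovalent palladium, CO insertion, methanolysis) gives the Baylis–Hillman-type hydroxy ester without handling but-3-enal.

**Step 7**
Reactants: 10 methyl 3-hydroxy-2-methylidenehex-5-enoate
Product: 11 methyl 3-acetoxy-2-methylidenehex-5-enoate (racemic)
Conditions: Ac2O (1.5 equiv), DMAP (5 mol%), pyridine, 0 °C
Reagents that add atoms: acetic anhydride, CC(=O)OC(C)=O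
Why: DMAP-catalysed acylation of the secondary allylic alcohol installs the leaving group for SN2′ substitution.

**Step 8**
Reactants: 11 methyl 3-acetoxy-2-methylidenehex-5-enoate
Product: 12 methyl (2E)-2-[(4,4,5,5-tetramethyl-1,3,2-dioxaborolan-2-yl)methyl]hexa-2,5-dienoate
Conditions: B2pin2 (1.2 equiv), CuCl (10 mol%), KOAc (1 equiv), LiCl (1 equiv), DMF, rt
Reagents that add atoms: bis(pinacolato)diboron, CC1(C)OB(OC1(C)C)B1OC(C)(C)C(C)(C)O1
Why: Copper-catalysed SN2′ borylation (borylcupration of the acrylate, then β-acetoxy elimination) gives the trisubstituted alkene with the allyl chain trans to CO2Me and cis to CH2Bpin, as is general for acrylate-derived Baylis–Hillman acetates.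

**Step 9**
Reactants: 6 (3S)-3-methylpent-4-ynal; 12 methyl (2E)-2-[(4,4,5,5-tetramethyl-1,3,2-dioxaborolan-2-yl)methyl]hexa-2,5-dienoate
Product: 14 (4R,5R)-3-methylidene-5-[(2S)-2-methylbut-3-yn-1-yl]-4-(prop-2-en-1-yl)oxolan-2-one, via homoallyl pinacol borate 13 (not isolated)
Conditions: (S)-TRIP phosphoric acid (5 mol%), toluene, –30 °C → rt, 48 h; then p-TsOH·H2O (10 mol%), rt
Reagents that add atoms: none
Why: Chiral-phosphoric-acid-catalysed allylboration through a chair transition state, in which the (S)-acid directs attack to the Si face of the aldehyde (C-8, R) and the γ-substituent cis to CH2B sits axial to give the syn adduct (C-7, R), whose borate then closes onto the ester to the cis-disubstituted α-methylene-γ-butyrolactone.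

**Step 10**
Reactants: 14 enyne lactone (as above); 15 but-3-en-2-one (5 equiv)
Product: 17 (3aR,7S,8aR)-7-methyl-3-methylidene-6-[(1E)-3-oxobut-1-en-1-yl]-3,3a,4,7,8,8a-hexahydro-2H-cyclohepta[b]furan-2-one (8-epi-xanthatin), via ring-closed triene 16 (not isolated)
Conditions: second-generation Grubbs catalyst RuCl2(=CHPh)(H2IMes)(PCy3) (10 mol%), CH2Cl2 (0.005 M), 40 °C
Reagents that add atoms: none
Why: Domino ring-closing enyne metathesis (exo mode, giving the cycloheptene with C1=C5 and a C-1 vinyl group) followed by E-selective cross metathesis of that vinyl group with the enone, while the electron-poor 1,1-disubstituted exocyclic alkene stays inert.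

**Step 11**
Reactants: 17 8-epi-xanthatin (two molecules)
Product: 18 Diels–Alder dimer (3S,5S,7R,8R,10S,11′S,7′R,8′R,10′S; C1=C2 alkene, 3-acetyl, H-3 cis to H-5)
Conditions: toluene (2 M), BHT (1 mol%), argon, sealed tube, 90 °C, 36 h; chromatography
Reagents that add atoms: none
Why: Thermal Diels–Alder dimerisation in which the C5=C1–C2=C3 diene of one molecule adds to the exocyclic C11′=C13′ alkene of another with C3–C11′/C5–C13′ ("ortho/para") orientation, lactone carbonyl endo and on the diene face opposite H-7, which sets C-3, C-5 and the spiro centre C-11′ under substrate control (minor isomers removed).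

**Step 12**
Reactants: 18 Diels–Alder dimer
Product: 21 target CNP0168949.1, via extended enolate 19 (not isolated), via C-1 hydroperoxide 20 (not isolated)
Conditions: O2 (1 atm), DBU (0.3 equiv), P(OEt)3 (1.5 equiv), MeCN, 0 °C
Reagents that add atoms: dioxygen, O=O
Why: Vinylogous enolate autoxidation in which DBU removes the doubly activated H-3, triplet oxygen adds to the γ-carbon C-1 axially and anti to the pseudo-axial H-5 (trans ring fusion, 1S), the alkene moves into conjugation (C2=C3) and the phosphite reduces the hydroperoxide in situ.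

## Compound list

1 | 3-methylideneoxolan-2-one (α-methylene-γ-butyrolactone) | C=C1CCOC1=O | starting material
2 | (3S)-3-methyloxolan-2-one | C[C@H]1CCOC1=O | intermediate
3 | (3S)-3-methyloxolan-2-ol (lactol, anomer mixture) | C[C@H]1CCOC1O | intermediate
4 | (2S)-4-hydroxy-2-methylbutanal (open-chain tautomer of 3) | O=C[C@@H](C)CCO | intermediate
5 | (3S)-3-methylpent-4-yn-1-ol | OCC[C@H](C)C#C | intermediate
6 | (3S)-3-methylpent-4-ynal | O=CC[C@H](C)C#C | intermediate
7 | 2-bromoprop-2-enal (2-bromoacrolein) | C=C(Br)C=O | starting material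
8 | allylmagnesium bromide | C=CC[Mg]Br | starting material
9 | 2-bromohexa-1,5-dien-3-ol (racemic) | C=CCC(O)C(Br)=C | intermediate
10 | methyl 3-hydroxy-2-methylidenehex-5-enoate (racemic) | C=CCC(O)C(=C)C(=O)OC | intermediate
11 | methyl 3-acetoxy-2-methylidenehex-5-enoate (racemic) | C=CCC(OC(C)=O)C(=C)C(=O)OC | intermediate
12 | methyl (2E)-2-[(4,4,5,5-tetramethyl-1,3,2-dioxaborolan-2-yl)methyl]hexa-2,5-dienoate | COC(=O)/C(CB1OC(C)(C)C(C)(C)O1)=C/CC=C | intermediate
13 | methyl (3R,4R,6S)-6-methyl-2-methylidene-3-(prop-2-en-1-yl)-4-[(4,4,5,5-tetramethyl-1,3,2-dioxaborolan-2-yl)oxy]oct-7-ynoate | C=C(C(=O)OC)[C@@H](CC=C)[C@H](OB1OC(C)(C)C(C)(C)O1)C[C@H](C)C#C | intermediate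
14 | (4R,5R)-3-methylidene-5-[(2S)-2-methylbut-3-yn-1-yl]-4-(prop-2-en-1-yl)oxolan-2-one | C=C1C(=O)O[C@H](C[C@H](C)C#C)[C@@H]1CC=C | intermediate
15 | but-3-en-2-one (methyl vinyl ketone) | C=CC(C)=O | starting material
16 | (3aR,7S,8aR)-6-ethenyl-7-methyl-3-methylidene-3,3a,4,7,8,8a-hexahydro-2H-cyclohepta[b]furan-2-one | C=C1C(=O)O[C@@H]2C[C@H](C)C(C=C)=CC[C@H]12 | intermediate
17 | 8-epi-xanthatin, (3aR,7S,8aR)-7-methyl-3-methylidene-6-[(1E)-3-oxobut-1-en-1-yl]-3,3a,4,7,8,8a-hexahydro-2H-cyclohepta[b]furan-2-one | C=C1C(=O)O[C@@H]2C[C@H](C)C(/C=C/C(C)=O)=CC[C@H]12 | intermediate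
18 | Diels–Alder dimer of 17 (3S,5S,7R,8R,10S,11′S,7′R,8′R,10′S; C1=C2, 3-acetyl) | C=C1C(=O)O[C@@H]2C[C@H](C)C3=C[C@H](C(C)=O)[C@@]4(C[C@@H]3C[C@H]12)C(=O)O[C@@H]1C[C@H](C)C(/C=C/C(C)=O)=CC[C@@H]14 | intermediate
19 | extended (C1=C2–C3=C4–O⁻) enolate of 18, DBU-H⁺ salt | C=C1C(=O)O[C@@H]2C[C@H](C)C3=CC(=C(C)[O-])[C@@]4(C[C@@H]3C[C@H]12)C(=O)O[C@@H]1C[C@H](C)C(/C=C/C(C)=O)=CC[C@@H]14.C1CCC2=[NH+]CCCN2CC1 | intermediate
20 | C-1 hydroperoxide of the target (1S) | C=C1C(=O)O[C@@H]2C[C@H](C)[C@@]3(OO)C=C(C(C)=O)[C@@]4(C[C@@H]3C[C@H]12)C(=O)O[C@@H]1C[C@H](C)C(/C=C/C(C)=O)=CC[C@@H]14 | intermediate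
21 | CNP0168949.1 (1S,5S,7R,8R,10S,11′S,7′R,8′R,10′S) | C=C1C(=O)O[C@@H]2C[C@H](C)[C@@]3(O)C=C(C(C)=O)[C@@]4(C[C@@H]3C[C@H]12)C(=O)O[C@@H]1C[C@H](C)C(/C=C/C(C)=O)=CC[C@@H]14 | target

## Summary

Total step count: 12. Longest linear sequence: 8 (steps 1–4 then 9–12; equally steps 5–8 then 9–12).

**Steps most likely to fail, with fallbacks**

Step 9 (the ester-deactivated boronate may react sluggishly, or catalyst control over C-7/C-8 may be incomplete). The fallback sets out from 6 and returns at 14. It sets the two centres by an auxiliary-controlled syn-aldol and closes the lactone by carbonylation. Pent-4-enoyl chloride is attached to lithiated (S)-4-benzyloxazolidin-2-one (n-BuLi, THF, –78 °C) to give (4S)-4-benzyl-3-(pent-4-enoyl)-1,3-oxazolidin-2-one F1. Its Z-boron enolate (Bu2BOTf, i-Pr2NEt, CH2Cl2, –78 → 0 °C) adds to 6 to give the Evans syn-aldol adduct F2. AlMe3/MeNHOMe·HCl converts this into the Weinreb amide F3, and Et3SiOTf/2,6-lutidine gives its triethylsilyl ether F4. MeMgBr (3 equiv, the first deprotonating the alkyne) gives the methyl ketone F5. KN(SiMe3)2/PhNTf2 at –78 °C gives the terminal enol triflate F6, and HF·pyridine frees the hydroxy enol triflate F7. Pd(PPh3)4, CO (1 atm), Bu3N and LiCl in MeCN at 65 °C then effect carbonylative lactonisation to 14.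

Step 11 (the electron-poor dienone may dimerise slowly, unselectively or oligomerise). The fallback sets out from 17 and returns at 18. It makes the diene electron-rich before the cycloaddition. Luche reduction (NaBH4, CeCl3·7H2O, MeOH, –78 °C) gives the allylic alcohol 4-dihydro-8-epi-xanthatin F8 (C-4 epimers). This dimerises under milder heating (toluene, 60 °C) as a normal-demand Diels–Alder reaction with the same C3–C11′/C5–C13′ orientation to give the dimeric diol F9. Dess–Martin periodinane then oxidises both carbinols to give 18.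

Step 12 (base and oxygen may attack the dienone or the methylene lactones, or the C-1 epimer may form). The fallback sets out from 14 and 17 and returns at 21. It hydroxylates before the second dienone exists. Heating 17 with excess 14 (5 equiv, toluene, 90 °C) gives the cross Diels–Alder adduct F10, whose only ketone is the C-4 acetyl. Me3SiOTf/Et3N (CH2Cl2, 0 °C) gives the conjugated trimethylsilyl dienol ether F11. Dimethyldioxirane (acetone, –78 °C; citric acid work-up) performs a vinylogous Rubottom oxidation at C-1 from the face anti to H-5 to give the hydroxy enone F12. Domino enyne metathesis/cross metathesis of F12 with 15 (second-generation Grubbs catalyst, CH2Cl2, 40 °C) then builds the second cycloheptene and dienone to give 21.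

## Further compounds

F1 | step 9 | (4S)-4-benzyl-3-(pent-4-enoyl)-1,3-oxazolidin-2-one | C=CCCC(=O)N1C(=O)OC[C@@H]1Cc1ccccc1
F2 | step 9 | (4S)-4-benzyl-3-[(2S,3R,5S)-3-hydroxy-5-methyl-2-(prop-2-en-1-yl)hept-6-ynoyl]-1,3-oxazolidin-2-one | O=C(N1C(=O)OC[C@@H]1Cc1ccccc1)[C@@H](CC=C)[C@H](O)C[C@H](C)C#C
F3 | step 9 | (2S,3R,5S)-3-hydroxy-N-methoxy-N,5-dimethyl-2-(prop-2-en-1-yl)hept-6-ynamide | CON(C)C(=O)[C@@H](CC=C)[C@H](O)C[C@H](C)C#C
F4 | step 9 | (2S,3R,5S)-N-methoxy-N,5-dimethyl-2-(prop-2-en-1-yl)-3-[(triethylsilyl)oxy]hept-6-ynamide | CON(C)C(=O)[C@@H](CC=C)[C@H](O[Si](CC)(CC)CC)C[C@H](C)C#C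
F5 | step 9 | (3S,4R,6S)-6-methyl-3-(prop-2-en-1-yl)-4-[(triethylsilyl)oxy]oct-7-yn-2-one | CC(=O)[C@@H](CC=C)[C@H](O[Si](CC)(CC)CC)C[C@H](C)C#C
F6 | step 9 | (3S,4R,6S)-6-methyl-3-(prop-2-en-1-yl)-4-[(triethylsilyl)oxy]oct-1-en-7-yn-2-yl trifluoromethanesulfonate | C=C(OS(=O)(=O)C(F)(F)F)[C@@H](CC=C)[C@H](O[Si](CC)(CC)CC)C[C@H](C)C#C
F7 | step 9 | (3S,4R,6S)-4-hydroxy-6-methyl-3-(prop-2-en-1-yl)oct-1-en-7-yn-2-yl trifluoromethanesulfonate | C=C(OS(=O)(=O)C(F)(F)F)[C@@H](CC=C)[C@H](O)C[C@H](C)C#C
F8 | step 11 | 4-dihydro-8-epi-xanthatin, (3aR,7S,8aR)-6-[(1E)-3-hydroxybut-1-en-1-yl]-7-methyl-3-methylidene-3,3a,4,7,8,8a-hexahydro-2H-cyclohepta[b]furan-2-one (C-4 epimers) | C=C1C(=O)O[C@@H]2C[C@H](C)C(/C=C/C(C)O)=CC[C@H]12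
F9 | step 11 | dimeric diol (4,4′-dihydro form of 18, carbinol epimers) | C=C1C(=O)O[C@@H]2C[C@H](C)C3=C[C@H](C(C)O)[C@@]4(C[C@@H]3C[C@H]12)C(=O)O[C@@H]1C[C@H](C)C(/C=C/C(C)O)=CC[C@@H]14
F10 | step 12 | cross Diels–Alder adduct of 17 (diene) and 14 (dienophile) | C=C1C(=O)O[C@@H]2C[C@H](C)C3=C[C@H](C(C)=O)[C@@]4(C[C@@H]3C[C@H]12)C(=O)O[C@H](C[C@H](C)C#C)[C@@H]4CC=C
F11 | step 12 | trimethylsilyl dienol ether of F10 | C=C1C(=O)O[C@@H]2C[C@H](C)C3=CC(=C(C)O[Si](C)(C)C)[C@@]4(C[C@@H]3C[C@H]12)C(=O)O[C@H](C[C@H](C)C#C)[C@@H]4CC=C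
F12 | step 12 | 1-hydroxy-2-en-4-one cross adduct (1S) | C=C1C(=O)O[C@@H]2C[C@H](C)[C@@]3(O)C=C(C(C)=O)[C@@]4(C[C@@H]3C[C@H]12)C(=O)O[C@H](C[C@H](C)C#C)[C@@H]4CC=C
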